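**Retrosynthetic overview**
1. Kuraridin 28 comes from the tetra‑MOM chalcone 27 by global acetal cleavage. 27 comes from a Claisen–Schmidt aldol condensation of acetophenone 23 with aldehyde 25, which is the key fragment‑joining C–C bond.
2. 23 comes from the C2‑symmetric arene 20 by ortho‑lithiation, acetaldehyde addition and oxidation.
3. The isopropenyl group of 20 comes from methyl ketone 19 by methylenation. 19 comes from acid 15 via a Weinreb amide. The (R) centre of 15 is set by Evans prenylation of imide 11.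
4. 11 comes from arylpropanoic acid 8. 8 comes from aldehyde 5 by Wittig, hydrogenation and saponification. 5 comes from directed ortho‑metalation of bis‑MOM 5‑methoxyresorcinol 2.
5. No ring is formed in the route; both benzene rings are bought (1 and 24).

Assumption: reagents that only deliver atoms (MOMCl, DMF, prenyl bromide and the like) are given by name and SMILES on the reagent line and are not numbered; the target stereocentre reads as (R) from the SMILES.

**Step 1**
Reactants: 1 5-methoxyresorcinol (3,5-dihydroxyanisole)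
Product: 2 1-methoxy-3,5-bis(methoxymethoxy)benzene
Conditions: MOMCl (2.5 eq), i-Pr2NEt (3 eq), CH2Cl2, 0 °C → rt
Reagents that add atoms: chloromethyl methyl ether (MOMCl), COCCl
Why: Williamson-type O-alkylation of both phenols gives base-stable MOM acetals that later serve as ortho-directing groups.

**Step 2**
Reactants: 2 1-methoxy-3,5-bis(methoxymethoxy)benzene
Product: 5 4-methoxy-2,6-bis(methoxymethoxy)benzaldehyde, via aryllithium 3 (not isolated), via lithium hemiaminal alkoxide 4 (not isolated)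
Conditions: n-BuLi (1.15 eq), TMEDA, THF, 0 °C, 1 h; DMF, 0 °C → rt; H2O
Reagents that add atoms: N,N-dimethylformamide, CN(C)C=O
Why: Directed ortho-metalation occurs at the carbon flanked by the two chelating OMOM groups (stronger directors than OMe), and DMF formylates the aryllithium.

**Step 3**
Reactants: 5 4-methoxy-2,6-bis(methoxymethoxy)benzaldehyde
Product: 6 ethyl (2E)-3-[4-methoxy-2,6-bis(methoxymethoxy)phenyl]prop-2-enoate
Conditions: Ph3P=CHCO2Et (1.3 eq), toluene, 100 °C
Reagents that add atoms: ethyl (triphenylphosphoranylidene)acetate, CCOC(=O)C=P(c1ccccc1)(c1ccccc1)c1ccccc1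
Why: Wittig olefination with a stabilised ylide tolerates the hindered, electron-rich aldehyde; the alkene geometry is irrelevant because it is hydrogenated next.

**Step 4**
Reactants: 6 ethyl (2E)-3-[4-methoxy-2,6-bis(methoxymethoxy)phenyl]prop-2-enoate
Product: 7 ethyl 3-[4-methoxy-2,6-bis(methoxymethoxy)phenyl]propanoate
Conditions: H2 (1 atm), 10% Pd/C, EtOAc, rt
Reagents that add atoms: none
Why: Catalytic hydrogenation saturates the conjugated alkene under neutral conditions that leave aryl MOM ethers and the ester untouched.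

**Step 5**
Reactants: 7 ethyl 3-[4-methoxy-2,6-bis(methoxymethoxy)phenyl]propanoate
Product: 8 3-[4-methoxy-2,6-bis(methoxymethoxy)phenyl]propanoic acid
Conditions: LiOH·H2O, THF/MeOH/H2O, rt; then cold 1 M HCl to pH 4
Reagents that add atoms: lithium hydroxide, [Li+].[OH-]
Why: Saponification of an unhindered ethyl ester; brief cold acidification to pH 4 does not cleave aryl MOM ethers.

**Step 6**
Reactants: 8 3-[4-methoxy-2,6-bis(methoxymethoxy)phenyl]propanoic acid; 9 (4R)-4-benzyl-1,3-oxazolidin-2-one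
Product: 11 (4R)-4-benzyl-3-{3-[4-methoxy-2,6-bis(methoxymethoxy)phenyl]propanoyl}-1,3-oxazolidin-2-one, via mixed pivalic anhydride 10 (not isolated)
Conditions: PivCl, Et3N, THF, −20 °C; then 9, LiCl, −20 °C → rt
Reagents that add atoms: none
Why: N-acylation of the Evans auxiliary through the mixed pivalic anhydride, which is attacked selectively at the less hindered carbonyl.

**Step 7**
Reactants: 11 (4R)-4-benzyl-3-{3-[4-methoxy-2,6-bis(methoxymethoxy)phenyl]propanoyl}-1,3-oxazolidin-2-one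
Product: 13 (4R)-4-benzyl-3-[(2R)-2-{[4-methoxy-2,6-bis(methoxymethoxy)phenyl]methyl}-5-methylhex-4-enoyl]-1,3-oxazolidin-2-one, via sodium Z-enolate 12 (not isolated)
Conditions: NaHMDS (1.1 eq), THF, −78 °C; prenyl bromide (3 eq), −78 → −40 °C
Reagents that add atoms: 1-bromo-3-methylbut-2-ene (prenyl bromide), CC(C)=CCBr
Why: Evans asymmetric alkylation, in which the chelated Z-enolate is shielded on one face by the (R)-benzyl group so prenyl bromide adds anti to it (Cα Re face) and sets the (2R) centre (dr ≥ 95:5 expected, minor isomer removed by chromatography).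

**Step 8**
Reactants: 13 (4R)-4-benzyl-3-[(2R)-2-{[4-methoxy-2,6-bis(methoxymethoxy)phenyl]methyl}-5-methylhex-4-enoyl]-1,3-oxazolidin-2-one
Product: 15 (2R)-2-{[4-methoxy-2,6-bis(methoxymethoxy)phenyl]methyl}-5-methylhex-4-enoic acid, via lithium peroxycarboxylate 14 (not isolated)
Conditions: LiOH, 30% H2O2, THF/H2O 3:1, 0 °C; aq. Na2SO3; cold 1 M HCl to pH 4
Reagents that add atoms: hydrogen peroxide, OO
Why: Hydroperoxide-mediated auxiliary cleavage attacks the exocyclic carbonyl selectively and without epimerisation, and the anionic peracid does not epoxidise the alkene before sulfite reduction.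

**Step 9**
Reactants: 15 (2R)-2-{[4-methoxy-2,6-bis(methoxymethoxy)phenyl]methyl}-5-methylhex-4-enoic acid
Product: 17 (2R)-N-methoxy-2-{[4-methoxy-2,6-bis(methoxymethoxy)phenyl]methyl}-N,5-dimethylhex-4-enamide, via acyl imidazole 16 (not isolated)
Conditions: CDI (1.2 eq), CH2Cl2, rt; then MeNH(OMe)·HCl (1.5 eq), rt
Reagents that add atoms: N,O-dimethylhydroxylamine hydrochloride, CNOC.Cl
Why: Amide coupling through the acyl imidazole gives the Weinreb amide under near-neutral conditions that neither epimerise the α-centre nor touch the MOM ethers.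

**Step 10**
Reactants: 17 (2R)-N-methoxy-2-{[4-methoxy-2,6-bis(methoxymethoxy)phenyl]methyl}-N,5-dimethylhex-4-enamide
Product: 19 (3R)-3-{[4-methoxy-2,6-bis(methoxymethoxy)phenyl]methyl}-6-methylhept-5-en-2-one, via magnesium hemiaminal chelate 18 (not isolated)
Conditions: MeMgBr (3 eq), THF, 0 °C; H2O
Reagents that add atoms: methylmagnesium bromide, C[Mg]Br
Why: Weinreb ketone synthesis, in which the stable chelate prevents over-addition and releases the ketone only on quench, so the α-centre never sees base as a ketone.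

**Step 11**
Reactants: 19 (3R)-3-{[4-methoxy-2,6-bis(methoxymethoxy)phenyl]methyl}-6-methylhept-5-en-2-one
Product: 20 5-methoxy-1,3-bis(methoxymethoxy)-2-[(2R)-5-methyl-2-(prop-1-en-2-yl)hex-4-en-1-yl]benzene
Conditions: Ph3PCH3Br (1.6 eq), KOt-Bu (1.5 eq), THF, 0 °C; then 19, 0 °C → rt
Reagents that add atoms: methyltriphenylphosphonium bromide, C[P+](c1ccccc1)(c1ccccc1)c1ccccc1.[Br-]
Why: Wittig methylenation with pre-formed ylide (phosphonium salt in slight excess, no free alkoxide) turns the acetyl group into the isopropenyl group, after which the stereocentre is allylic and no longer epimerisable.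

**Step 12**
Reactants: 20 5-methoxy-1,3-bis(methoxymethoxy)-2-[(2R)-5-methyl-2-(prop-1-en-2-yl)hex-4-en-1-yl]benzene
Product: 22 1-{6-methoxy-2,4-bis(methoxymethoxy)-3-[(2R)-5-methyl-2-(prop-1-en-2-yl)hex-4-en-1-yl]phenyl}ethan-1-ol (both carbinol epimers), via aryllithium 21 (not isolated)
Conditions: n-BuLi (1.15 eq), TMEDA, THF, −20 → 0 °C; CH3CHO (3 eq), −78 °C; H2O
Reagents that add atoms: acetaldehyde, CC=O
Why: Directed ortho-metalation at the ring CH flanked by OMOM and OMe (the two free ring positions are equivalent by rotation about the Ar–CH2 bond) followed by 1,2-addition to acetaldehyde; the carbinol centre is destroyed in the next step.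

**Step 13**
Reactants: 22 1-{6-methoxy-2,4-bis(methoxymethoxy)-3-[(2R)-5-methyl-2-(prop-1-en-2-yl)hex-4-en-1-yl]phenyl}ethan-1-ol
Product: 23 1-{6-methoxy-2,4-bis(methoxymethoxy)-3-[(2R)-5-methyl-2-(prop-1-en-2-yl)hex-4-en-1-yl]phenyl}ethan-1-one
Conditions: Dess–Martin periodinane (1.3 eq), CH2Cl2, 0 °C → rt
Reagents that add atoms: none
Why: Dess–Martin oxidation of the benzylic secondary alcohol is mild enough to spare the MOM ethers and both alkenes.

**Step 14**
Reactants: 24 2,4-dihydroxybenzaldehyde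
Product: 25 2,4-bis(methoxymethoxy)benzaldehyde
Conditions: MOMCl (3 eq), K2CO3 (4 eq), acetone, 0 → 50 °C
Reagents that add atoms: chloromethyl methyl ether (MOMCl), COCCl
Why: Williamson-type O-alkylation; excess reagent and warming also protect the hydrogen-bonded 2-OH so that no phenoxide deactivates the aldehyde in the aldol step.

**Step 15**
Reactants: 23 1-{6-methoxy-2,4-bis(methoxymethoxy)-3-[(2R)-5-methyl-2-(prop-1-en-2-yl)hex-4-en-1-yl]phenyl}ethan-1-one; 25 2,4-bis(methoxymethoxy)benzaldehyde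
Product: 27 (2E)-3-[2,4-bis(methoxymethoxy)phenyl]-1-{6-methoxy-2,4-bis(methoxymethoxy)-3-[(2R)-5-methyl-2-(prop-1-en-2-yl)hex-4-en-1-yl]phenyl}prop-2-en-1-one, via aldol adduct 26 (not isolated)
Conditions: KOH (5 eq), EtOH/H2O, rt → 50 °C
Reagents that add atoms: none
Why: Claisen–Schmidt aldol condensation between the only enolisable ketone and a non-enolisable aldehyde; E1cB dehydration gives the conjugated (E)-chalcone, and the non-acidic side-chain centre is untouched.

**Step 16**
Reactants: 27 (2E)-3-[2,4-bis(methoxymethoxy)phenyl]-1-{6-methoxy-2,4-bis(methoxymethoxy)-3-[(2R)-5-methyl-2-(prop-1-en-2-yl)hex-4-en-1-yl]phenyl}prop-2-en-1-one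
Product: 28 kuraridin, (2E)-3-(2,4-dihydroxyphenyl)-1-{2,4-dihydroxy-6-methoxy-3-[(2R)-5-methyl-2-(prop-1-en-2-yl)hex-4-en-1-yl]phenyl}prop-2-en-1-one
Conditions: HCl (ca. 1 M) in MeOH, rt → 40 °C, stopped as soon as the last MOM group is gone (HPLC)
Reagents that add atoms: none
Why: Acid-catalysed transacetalisation to methanol removes all four aryl MOM groups, as in closely related prenylated 2'-hydroxy-6'-methoxychalcones, while short time and low temperature limit alkene hydroalkoxylation and flavanone closure.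

**Compound list**
1 | 5-methoxyresorcinol (3,5-dihydroxyanisole) | COc1cc(O)cc(O)c1 | starting material
2 | 1-methoxy-3,5-bis(methoxymethoxy)benzene | COCOc1cc(OC)cc(OCOC)c1 | intermediate
3 | aryllithium: [4-methoxy-2,6-bis(methoxymethoxy)phenyl]lithium | [Li]c1c(OCOC)cc(OC)cc1OCOC | intermediate
4 | lithium hemiaminal alkoxide: lithium (dimethylamino)[4-methoxy-2,6-bis(methoxymethoxy)phenyl]methanolate | CN(C)C(O[Li])c1c(OCOC)cc(OC)cc1OCOC | intermediate
5 | 4-methoxy-2,6-bis(methoxymethoxy)benzaldehyde | O=Cc1c(OCOC)cc(OC)cc1OCOC | intermediate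
6 | ethyl (2E)-3-[4-methoxy-2,6-bis(methoxymethoxy)phenyl]prop-2-enoate | CCOC(=O)/C=C/c1c(OCOC)cc(OC)cc1OCOC | intermediate
7 | ethyl 3-[4-methoxy-2,6-bis(methoxymethoxy)phenyl]propanoate | CCOC(=O)CCc1c(OCOC)cc(OC)cc1OCOC | intermediate
8 | 3-[4-methoxy-2,6-bis(methoxymethoxy)phenyl]propanoic acid | OC(=O)CCc1c(OCOC)cc(OC)cc1OCOC | intermediate
9 | (4R)-4-benzyl-1,3-oxazolidin-2-one | O=C1N[C@H](Cc2ccccc2)CO1 | starting material
10 | mixed pivalic anhydride: 2,2-dimethylpropanoic 3-[4-methoxy-2,6-bis(methoxymethoxy)phenyl]propanoic anhydride | CC(C)(C)C(=O)OC(=O)CCc1c(OCOC)cc(OC)cc1OCOC | intermediate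
11 | (4R)-4-benzyl-3-{3-[4-methoxy-2,6-bis(methoxymethoxy)phenyl]propanoyl}-1,3-oxazolidin-2-one | O=C(CCc1c(OCOC)cc(OC)cc1OCOC)N1C(=O)OC[C@H]1Cc1ccccc1 | intermediate
12 | sodium Z-enolate of 11 | [Na]O/C(=C\Cc1c(OCOC)cc(OC)cc1OCOC)N1C(=O)OC[C@H]1Cc1ccccc1 | intermediate
13 | (4R)-4-benzyl-3-[(2R)-2-{[4-methoxy-2,6-bis(methoxymethoxy)phenyl]methyl}-5-methylhex-4-enoyl]-1,3-oxazolidin-2-one | O=C([C@H](CC=C(C)C)Cc1c(OCOC)cc(OC)cc1OCOC)N1C(=O)OC[C@H]1Cc1ccccc1 | intermediate
14 | lithium peroxycarboxylate: lithium (2R)-2-{[4-methoxy-2,6-bis(methoxymethoxy)phenyl]methyl}-5-methylhex-4-eneperoxoate | [Li+].[O-]OC(=O)[C@H](CC=C(C)C)Cc1c(OCOC)cc(OC)cc1OCOC | intermediate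
15 | (2R)-2-{[4-methoxy-2,6-bis(methoxymethoxy)phenyl]methyl}-5-methylhex-4-enoic acid | OC(=O)[C@H](CC=C(C)C)Cc1c(OCOC)cc(OC)cc1OCOC | intermediate
16 | acyl imidazole: (2R)-1-(imidazol-1-yl)-2-{[4-methoxy-2,6-bis(methoxymethoxy)phenyl]methyl}-5-methylhex-4-en-1-one | O=C([C@H](CC=C(C)C)Cc1c(OCOC)cc(OC)cc1OCOC)n1ccnc1 | intermediate
17 | (2R)-N-methoxy-2-{[4-methoxy-2,6-bis(methoxymethoxy)phenyl]methyl}-N,5-dimethylhex-4-enamide | CON(C)C(=O)[C@H](CC=C(C)C)Cc1c(OCOC)cc(OC)cc1OCOC | intermediate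
18 | magnesium hemiaminal chelate: bromomagnesium alkoxide of the MeMgBr adduct of 17 (new carbinol centre undefined) | CON(C)C(C)(O[Mg]Br)[C@H](CC=C(C)C)Cc1c(OCOC)cc(OC)cc1OCOC | intermediate
19 | (3R)-3-{[4-methoxy-2,6-bis(methoxymethoxy)phenyl]methyl}-6-methylhept-5-en-2-one | CC(=O)[C@H](CC=C(C)C)Cc1c(OCOC)cc(OC)cc1OCOC | intermediate
20 | 5-methoxy-1,3-bis(methoxymethoxy)-2-[(2R)-5-methyl-2-(prop-1-en-2-yl)hex-4-en-1-yl]benzene | C=C(C)[C@H](CC=C(C)C)Cc1c(OCOC)cc(OC)cc1OCOC | intermediate
21 | aryllithium: {6-methoxy-2,4-bis(methoxymethoxy)-3-[(2R)-5-methyl-2-(prop-1-en-2-yl)hex-4-en-1-yl]phenyl}lithium | [Li]c1c(OC)cc(OCOC)c(C[C@@H](CC=C(C)C)C(C)=C)c1OCOC | intermediate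
22 | 1-{6-methoxy-2,4-bis(methoxymethoxy)-3-[(2R)-5-methyl-2-(prop-1-en-2-yl)hex-4-en-1-yl]phenyl}ethan-1-ol (both carbinol epimers) | CC(O)c1c(OC)cc(OCOC)c(C[C@@H](CC=C(C)C)C(C)=C)c1OCOC | intermediate
23 | 1-{6-methoxy-2,4-bis(methoxymethoxy)-3-[(2R)-5-methyl-2-(prop-1-en-2-yl)hex-4-en-1-yl]phenyl}ethan-1-one | CC(=O)c1c(OC)cc(OCOC)c(C[C@@H](CC=C(C)C)C(C)=C)c1OCOC | intermediate
24 | 2,4-dihydroxybenzaldehyde | O=Cc1ccc(O)cc1O | starting material
25 | 2,4-bis(methoxymethoxy)benzaldehyde | COCOc1ccc(C=O)c(OCOC)c1 | intermediate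
26 | aldol adduct: 3-[2,4-bis(methoxymethoxy)phenyl]-3-hydroxy-1-{6-methoxy-2,4-bis(methoxymethoxy)-3-[(2R)-5-methyl-2-(prop-1-en-2-yl)hex-4-en-1-yl]phenyl}propan-1-one (carbinol centre undefined) | O=C(CC(O)c1ccc(OCOC)cc1OCOC)c1c(OC)cc(OCOC)c(C[C@@H](CC=C(C)C)C(C)=C)c1OCOC | intermediate
27 | (2E)-3-[2,4-bis(methoxymethoxy)phenyl]-1-{6-methoxy-2,4-bis(methoxymethoxy)-3-[(2R)-5-methyl-2-(prop-1-en-2-yl)hex-4-en-1-yl]phenyl}prop-2-en-1-one | O=C(/C=C/c1ccc(OCOC)cc1OCOC)c1c(OC)cc(OCOC)c(C[C@@H](CC=C(C)C)C(C)=C)c1OCOC | intermediate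
28 | kuraridin, (2E)-3-(2,4-dihydroxyphenyl)-1-{2,4-dihydroxy-6-methoxy-3-[(2R)-5-methyl-2-(prop-1-en-2-yl)hex-4-en-1-yl]phenyl}prop-2-en-1-one | C=C(C)[C@H](CC=C(C)C)Cc1c(O)cc(OC)c(C(=O)/C=C/c2ccc(O)cc2O)c1O | target

**Totals**
Total step count: 16. Longest linear sequence: 15 steps (steps 1–13, 15 and 16; step 14 is a one-step side branch).

**Three steps most likely to fail, with fallbacks**

The final deprotection (step 16) is the most fragile. Protic acid can add a phenol across the isopropenyl or prenyl double bond (chroman formation) and can close the 2'-hydroxychalcone to the flavanone. The fallback avoids Brønsted acid and sets out from 27. Treatment with TMSOTf and 2,2'-bipyridyl in CH2Cl2 at 0 °C exchanges each aryl methoxymethyl acetal for a silyl ether, with the methoxymethyl cation trapped by bipyridyl. This gives kuraridin tetrakis(trimethylsilyl) ether F1, and stirring F1 with water/MeOH at room temperature hydrolyses the aryl silyl ethers under neutral conditions and returns to the route at 28.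

The ring lithiation and acetaldehyde trapping (step 12) may suffer from incomplete or unselective metalation of a substrate that carries allylic and benzylic hydrogens, or from enolisation of acetaldehyde by the hindered aryllithium. The fallback uses no carbanion and sets out from 20. Electrophilic bromination with NBS (1.0 eq, MeCN, −40 °C, dark) occurs at the only free, strongly activated ring position much faster than at the alkenes. This gives 2-bromo-1-methoxy-3,5-bis(methoxymethoxy)-4-[(2R)-5-methyl-2-(prop-1-en-2-yl)hex-4-en-1-yl]benzene F2. Stille coupling of F2 with tributyl(1-ethoxyvinyl)stannane (Pd2(dba)3, P(t-Bu)3, CsF, dioxane, 90 °C) gives the aryl enol ether 2-(1-ethoxyethenyl)-1-methoxy-3,5-bis(methoxymethoxy)-4-[(2R)-5-methyl-2-(prop-1-en-2-yl)hex-4-en-1-yl]benzene F3. Brief hydrolysis of F3 (PPTS, acetone/H2O, rt) returns to the route at 23, bypassing 21 and 22.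

The Wittig methylenation (step 11) may partly epimerise the α-branched methyl ketone through enolisation by the basic ylide, or stall for steric reasons. The fallback is a two-stage Peterson olefination and sets out from 19. Addition of the non-basic organocerium reagent from Me3SiCH2Li and CeCl3 (THF, −78 °C) gives the β-hydroxysilane (3R)-3-{[4-methoxy-2,6-bis(methoxymethoxy)phenyl]methyl}-2,6-dimethyl-1-(trimethylsilyl)hept-5-en-2-ol F4 without enolisation. Syn-elimination from F4 with KH in THF (0 °C → rt) returns to the route at 20.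

**Further compounds**
F1 | step 16 | kuraridin tetrakis(trimethylsilyl) ether | C=C(C)[C@H](CC=C(C)C)Cc1c(O[Si](C)(C)C)cc(OC)c(C(=O)/C=C/c2ccc(O[Si](C)(C)C)cc2O[Si](C)(C)C)c1O[Si](C)(C)C
F2 | step 12 | 2-bromo-1-methoxy-3,5-bis(methoxymethoxy)-4-[(2R)-5-methyl-2-(prop-1-en-2-yl)hex-4-en-1-yl]benzene | Brc1c(OC)cc(OCOC)c(C[C@@H](CC=C(C)C)C(C)=C)c1OCOC
F3 | step 12 | 2-(1-ethoxyethenyl)-1-methoxy-3,5-bis(methoxymethoxy)-4-[(2R)-5-methyl-2-(prop-1-en-2-yl)hex-4-en-1-yl]benzene | CCOC(=C)c1c(OC)cc(OCOC)c(C[C@@H](CC=C(C)C)C(C)=C)c1OCOC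
F4 | step 11 | (3R)-3-{[4-methoxy-2,6-bis(methoxymethoxy)phenyl]methyl}-2,6-dimethyl-1-(trimethylsilyl)hept-5-en-2-ol (carbinol centre undefined) | C[Si](C)(C)CC(C)(O)[C@H](CC=C(C)C)Cc1c(OCOC)cc(OC)cc1OCOC
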